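The numbers of this flask are invented; the flask was simulated.

- Seconds are what I count in this run: substrate must pass to intermediate A, then to intermediate B, then to target, and each passage costs on average one lifetime, so the lifetimes add to 51.3 s, and this sum is what I carry as the transit time.

| flask | substrate | capture agent | remark | time |
|---|---|---|---|---|
| theta | 1.0 mM | 0.100 mM | one stirred flow tank at steady state, fed with the mixture as stated, mean residence time 12 s |  |
| epsilon | 1.0 mM | 0.100 mM | a closed flask charged with all of it at once and left for 12 s | 12 s |
| zeta | 1.0 mM (fed, over 9.60 s) | 0.100 mM | all but substrate at the start; substrate goes in evenly over 9.60 s, the run ends at 12 s | 12 s |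
| beta | 1.0 mM | 0.100 mM | one stirred flow tank at steady state, fed with the mixture as stated, mean residence time 36.0 s |  |

- the set-up with the highest amount of target at the outlet or at the end, in percent of the substrate put in ("none" if the first two lie within 2 percentage points) (theta / epsilon / zeta / beta / none)
- amount of target at the outlet or at the end, in percent of the substrate put in, theta
- amount of target at the outlet or at the end, in percent of the substrate put in, epsilon
- amount of target at the outlet or at the end, in percent of the substrate put in, zeta
- amount of target at the outlet or at the end, in percent of the substrate put in, beta

- in percentages every species weighs as the substrate in it: one idle adduct counts as two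
- for target the idle adduct is counted in
- the stated concentrations are those of everything mixed, before any reaction; amounts are the same in each set-up
- the feed brings no volume worth counting
- in an amount of target, one idle adduct counts as one target
- run time (epsilon): 12 s

    substrate → intermediate A (k1 = 0.23 s⁻¹)
    intermediate A → intermediate B (k2 = 0.033 s⁻¹)
    intermediate B → target (k3 = 0.060 s⁻¹)
    substrate + target ⇌ idle adduct, settled at all times (K4 = 3000 M⁻¹)
    substrate → decomposition product (k5 = 6.5 × 10⁻⁵ s⁻¹)
    intermediate A + capture agent → trapped intermediate (k6 = 17 M⁻¹ s⁻¹)

- My bench rule takes the symmetric case as the zero of the scale: if arrivals spread evenly round their mean, a fraction 0.5 of the charge has arrived at the transit time.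
- The border of that rule shows at once, since epsilon is read at 0.234 of the transit time, earlier than the mark, so the rule tells me the reading lies in the early tail and gives me no number.
- For that tail I use the fact that substrate goes quicker than either intermediate, so I book its lifetime as dead time, which leaves 7.65 s in epsilon, and target then grows with the square of that time, to 5.80% of the charge.
- I drop capture, a pseudo-first-order leak at 0.00170 s⁻¹, since it runs slower than the passing of intermediate A into intermediate B.
- In zeta, the portions fed early enough to clear the dead time make up 0.797 of the charge, and when I give them the square law at their mean age after the dead time, 3.83 s, I get 1.16%.
- For the tanks, each step passes a share equal to its rate constant times the residence time, over one plus that product, and the shares multiply, so theta, whose residence time equals 12 s, gives 8.72% and beta, at 36.0 s, gives 33.1%.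
- I commit to beta as the best set-up.
- The forecast gives 8.3% for theta, 5.45% for epsilon, 2.02% for zeta and 30.1% for beta, with the choice beta: “Beta wins clearly, because residence time dominates.”
- The simulation gives 8.29% for theta, 5.46% for epsilon, 2.02% for zeta and 30.1% for beta, and the highest is beta.

- In zeta the mean moment of feeding, 4.80 s, adds to the transit time to make 56.1 s, and the reading at 12 s stands at 0.214 of that mark, in the early tail, with target at 2.02% and intermediate A at 64.5%; the same flask read at 50 s stands at 0.891 of the mark, so the rule puts it near 0.5 of the charge, and its target reads 51.2%, with intermediate B at 20.4%.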